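The C2–C3 bond of ring C of the middle unit is the one disconnection on which the route rests. In that ring C2 sits at the acetal oxidation level between O1 and ring B, C3 carries the gallate oxygen and C4 is benzylic to the electron-rich ring A. An O1-bound oxocarbenium carbon and a Z-enol gallate on ring A should therefore close ring C in one acid-triggered Prins operation that sets the 2,3-cis-3,4-trans triad, leaves the gallate on O3 and puts a 2-ethoxyethoxy leaving group on C4. The precursor is the benzylated top unit joined through its C4 to C8 of ring A, whose O1 carries a mixed aryl 2-ethoxyethyl acetal of tribenzyloxybenzaldehyde and whose C4a carries the (Z)-2-(tribenzylgalloyloxy)vinyl group.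

Key step: step 10

Remark: the acetal on O1 is built as the 2-ethoxyethyl and not as the methyl acetal, so that the alkoxide leaving on ionisation is the nucleophile wanted on C4 and no second alcohol competes there; bonds formed and carbon skeleton are unchanged. 3,5-Bis(benzyloxy)phenol and 3,4,5-tris(benzyloxy)benzoic acid are taken as purchased.

Abbreviations: T = hexa-O-benzyl-(−)-epigallocatechin-4β-yl, i.e. (2R,3R)-3,5,7-tris(benzyloxy)-2-[3,4,5-tris(benzyloxy)phenyl]chroman-4-yl bonded through C4 on the face opposite to the 3-benzyloxy and 2-aryl groups (3,4-trans); Ar = 3,4,5-tris(benzyloxy)phenyl.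

Step 1
Reactants: 1 (−)-epigallocatechin
Product: 2 5,7,3′,4′,5′-penta-O-benzyl-(−)-epigallocatechin
Conditions: BnBr (5.5 equiv), K2CO3, DMF, 0 °C to rt, Ar
Reagents that add atoms: benzyl bromide, BrCc1ccccc1
Why: Williamson etherification of the five phenols with carbonate, which does not deprotonate the secondary 3-OH, run cold and oxygen-free so that C2 and C3 (2R,3R) are not epimerised.

Step 2
Reactants: 2 penta-O-benzyl-epigallocatechin; 3 2-ethoxyethanol
Product: 4 4β-(2-ethoxyethoxy)-5,7,3′,4′,5′-penta-O-benzyl-(−)-epigallocatechin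
Conditions: DDQ (2 equiv), 3 (5 equiv), CH2Cl2, rt
Reagents that add atoms: none
Why: DDQ benzylic oxidation removes hydride from C4 (ortho and para to the ring A benzyloxy groups) and the alcohol captures the cation on the face opposite to the cis 2-aryl and 3-hydroxyl groups, which sets C4 as 4S (3,4-trans).

Step 3
Reactants: 4 4β-(2-ethoxyethoxy) alcohol
Product: 5 3-O-benzyl-4β-(2-ethoxyethoxy)-5,7,3′,4′,5′-penta-O-benzyl-(−)-epigallocatechin (top-unit electrophile)
Conditions: NaH, BnBr, Bu4NI (cat.), THF/DMF, 0 °C to rt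
Reagents that add atoms: benzyl bromide, BrCc1ccccc1
Why: Williamson etherification of the secondary alkoxide, to which the C4 ether and the three stereocentres are inert.

Step 4
Reactants: 5 top-unit electrophile; 6 3,5-bis(benzyloxy)phenol
Product: 7 3,5-bis(benzyloxy)-2-T-phenol
Conditions: 6 (4 equiv), TMSOTf (0.2 equiv), CH2Cl2, 4 Å MS, −78 to −40 °C; Et3N
Reagents that add atoms: none
Why: Friedel–Crafts alkylation of the phenol by the C4 benzylic cation, which should go to the carbon beside the hydroxyl (flanked by OH and only one benzyloxy group, like C8 of a flavan, and also reached by reversible O-alkylation and O-to-C shift) and enter anti to the 3-benzyloxy and 2-aryl groups, which sets the top C4 as 4β (3,4-trans).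

Step 5
Reactants: 7 3,5-bis(benzyloxy)-2-T-phenol
Product: 8 4,6-bis(benzyloxy)-2-hydroxy-3-T-benzaldehyde
Conditions: MgCl2, Et3N, (CH2O)n, THF, reflux
Reagents that add atoms: paraformaldehyde (as formaldehyde), C=O
Why: magnesium-phenoxide-directed ortho-formylation (Casnati–Skattebøl reaction), which delivers formaldehyde only to a carbon next to the phenol oxygen, and only one such carbon is free.

Step 6
Reactants: 9 3,4,5-tris(benzyloxy)benzaldehyde; 3 2-ethoxyethanol
Product: 10 3,4,5-tris(benzyloxy)benzaldehyde bis(2-ethoxyethyl) acetal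
Conditions: 3 (8 equiv), p-TsOH (cat.), toluene, reflux, Dean–Stark trap; Et3N
Reagents that add atoms: none
Why: acid-catalysed acetalisation driven by azeotropic removal of water, to which the benzyl ethers are inert.

Step 7
Reactants: 10 bis(2-ethoxyethyl) acetal; 8 4,6-bis(benzyloxy)-2-hydroxy-3-T-benzaldehyde
Product: 12 4,6-bis(benzyloxy)-2-[Ar(2-ethoxyethoxy)methoxy]-3-T-benzaldehyde, via α-chloro ether 11 (not isolated)
Conditions: 10, AcCl, ZnBr2 (cat.), toluene, rt; then 8, NaH, THF/DMF, 0 °C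
Reagents that add atoms: none
Why: acetal–acyl chloride exchange gives the α-chloro ether, which O-alkylates the sodium phenoxide (Williamson-type alkylation with an α-halo ether, as in MOM or MEM protection) to a base-stable mixed acetal, obtained as both epimers at the acetal carbon, which is of no consequence.

Step 8
Reactants: 12 mixed-acetal aldehyde
Product: 13 1,5-bis(benzyloxy)-2-ethynyl-3-[Ar(2-ethoxyethoxy)methoxy]-4-T-benzene
Conditions: dimethyl (1-diazo-2-oxopropyl)phosphonate, K2CO3, MeOH/THF, 0 °C to rt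
Reagents that add atoms: dimethyl (1-diazo-2-oxopropyl)phosphonate, CC(=O)C(=[N+]=[N-])P(=O)(OC)OC
Why: Ohira–Bestmann (Seyferth–Gilbert) homologation of the aldehyde to the terminal alkyne under carbonate in methanol, conditions to which the mixed acetal, the benzyl ethers and the stereocentres are inert.

Step 9
Reactants: 13 ethynyl arene; 14 3,4,5-tris(benzyloxy)benzoic acid
Product: 15 (Z)-2-{2,4-bis(benzyloxy)-6-[Ar(2-ethoxyethoxy)methoxy]-5-T-phenyl}ethenyl 3,4,5-tris(benzyloxy)benzoate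
Conditions: [RuCl2(p-cymene)]2 (2 mol %), P(4-ClC6H4)3, DMAP, toluene, 60 °C
Reagents that add atoms: none
Why: ruthenium-catalysed anti-Markovnikov hydro-acyloxylation of the terminal alkyne through a ruthenium vinylidene, in which the carboxylate adds to the metal-bound carbon and protonolysis leaves carboxylate and aryl group cis (Z), while the already capped phenol cannot close to a benzofuran and DMAP buffers the acid.

Step 10
Reactants: 15 Z-enol gallate acetal; 3 2-ethoxyethanol
Product: 18 top–middle dimer gallate carrying a 4β-(2-ethoxyethoxy) group on the middle unit, via aryl oxocarbenium triflate 16 (not isolated), via dioxolanylium triflate 17 (not isolated)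
Conditions: TMSOTf (0.2 equiv), 2,6-di-tert-butyl-4-methylpyridine (0.05 equiv), CH2Cl2 (0.005 M), 4 Å MS, −78 °C; then 3 (3 equiv), −78 to −40 °C; Et3N
Reagents that add atoms: none
Why: Proposed new method: TMSOTf silylates the glycol-ether arm of the acetal, which leaves as its silyl ether and gives the E aryl oxocarbenium ion 16; C3 of the Z-enol gallate adds to its carbon (the new C2–C3 bond), the charge passes to C4, which is benzylic to ring A with oxygen substituents ortho and para, the gallate carbonyl oxygen closes onto C4 to give the cis-fused dioxolan-2-ylium ion 17, and the released silyl ether or added 3 opens 17 at C4 with inversion while TMSOTf is regenerated. The closest known reaction type is the Prins cyclisation of an acetal-derived oxocarbenium ion onto a Z alkene with interception of the cation by a neighbouring ester; an enol ester as the alkene and a phenol-derived oxocarbenium ion are the untested elements. Ring C closes in a 6-endo-trig mode, and the transient dioxolanylium ring formed by neighbouring-group participation is opened again. C2 and C3 are set together in a half-chair transition state with the ring B aryl group pseudo-equatorial on the E oxocarbenium carbon and, the alkene being Z, the acyloxy group pseudo-axial on C3, hence 2,3-cis; C4 is set trans to O3 by participation followed by backside opening. The step needs bonding at C3 and not at C4 (secured by the styrene polarity that the trioxygenated ring A imposes), ionisation on the alkyl and not the aryl oxygen of the acetal (the glycol-ether arm is the better silyl acceptor, and only the aryl oxocarbenium ion has an intramolecular, irreversible exit), and one face of the oxocarbenium ion (2R,3R), which rests on shielding by the top unit on C8 beside O1 and is the least certain element.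

Step 11
Reactants: 18 dimer gallate with C4 leaving group; 2 penta-O-benzyl-epigallocatechin
Product: 19 nonadeca-O-benzyl trimer
Conditions: 2 (4 equiv), TMSOTf (0.2 equiv), CH2Cl2, −78 to −20 °C; Et3N
Reagents that add atoms: none
Why: Friedel–Crafts alkylation of C8 of 2 (the most nucleophilic ring A carbon of a benzylated flavan-3-ol) by the C4 cation of 18, which forms with gallate participation and is therefore opened anti to O3, so that C4 stays 4β (3,4-trans), while the excess of 2 suppresses self-condensation.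

Step 12
Reactants: 19 nonadeca-O-benzyl trimer
Product: 20 (−)-epigallocatechin-(4β→8)-(−)-epigallocatechin 3-O-gallate-(4β→8)-(−)-epigallocatechin
Conditions: H2 (1 atm), Pd(OH)2/C, THF/MeOH/H2O, rt
Reagents that add atoms: none
Why: hydrogenolysis of the nineteen benzyl ethers over palladium, which should leave the gallate ester, the two interflavan bonds and the eight stereocentres untouched.

Compound list

1 | (−)-epigallocatechin, (2R,3R)-2-(3,4,5-trihydroxyphenyl)chroman-3,5,7-triol | O[C@@H]1Cc2c(O)cc(O)cc2O[C@@H]1c1cc(O)c(O)c(O)c1 | starting material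

2 | 5,7,3′,4′,5′-penta-O-benzyl-(−)-epigallocatechin, (2R,3R)-5,7-bis(benzyloxy)-2-[3,4,5-tris(benzyloxy)phenyl]chroman-3-ol | O[C@@H]1Cc2c(OCc9ccccc9)cc(OCc9ccccc9)cc2O[C@@H]1c1cc(OCc9ccccc9)c(OCc9ccccc9)c(OCc9ccccc9)c1 | intermediate

3 | 2-ethoxyethanol | OCCOCC | starting material

4 | (2R,3R,4S)-5,7-bis(benzyloxy)-4-(2-ethoxyethoxy)-2-[3,4,5-tris(benzyloxy)phenyl]chroman-3-ol (2,3-cis-3,4-trans) | O[C@@H]1[C@@H](OCCOCC)c2c(OCc9ccccc9)cc(OCc9ccccc9)cc2O[C@@H]1c1cc(OCc9ccccc9)c(OCc9ccccc9)c(OCc9ccccc9)c1 | intermediate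

5 | (2R,3R,4S)-3,5,7-tris(benzyloxy)-4-(2-ethoxyethoxy)-2-[3,4,5-tris(benzyloxy)phenyl]chromane (2,3-cis-3,4-trans) | C(c9ccccc9)O[C@@H]1[C@@H](OCCOCC)c2c(OCc9ccccc9)cc(OCc9ccccc9)cc2O[C@@H]1c1cc(OCc9ccccc9)c(OCc9ccccc9)c(OCc9ccccc9)c1 | intermediate

6 | 3,5-bis(benzyloxy)phenol | Oc1cc(OCc9ccccc9)cc(OCc9ccccc9)c1 | starting material

7 | 3,5-bis(benzyloxy)-2-T-phenol | Oc1cc(OCc9ccccc9)cc(OCc9ccccc9)c1[C@H]3c4c(OCc9ccccc9)cc(OCc9ccccc9)cc4O[C@H](c4cc(OCc9ccccc9)c(OCc9ccccc9)c(OCc9ccccc9)c4)[C@@H]3OCc9ccccc9 | intermediate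

8 | 4,6-bis(benzyloxy)-2-hydroxy-3-T-benzaldehyde | O=Cc1c(OCc9ccccc9)cc(OCc9ccccc9)c([C@H]3c4c(OCc9ccccc9)cc(OCc9ccccc9)cc4O[C@H](c4cc(OCc9ccccc9)c(OCc9ccccc9)c(OCc9ccccc9)c4)[C@@H]3OCc9ccccc9)c1O | intermediate

9 | 3,4,5-tris(benzyloxy)benzaldehyde | O=Cc1cc(OCc9ccccc9)c(OCc9ccccc9)c(OCc9ccccc9)c1 | starting material

10 | 1,2,3-tris(benzyloxy)-5-[bis(2-ethoxyethoxy)methyl]benzene | CCOCCOC(OCCOCC)c1cc(OCc9ccccc9)c(OCc9ccccc9)c(OCc9ccccc9)c1 | intermediate

11 | 1,2,3-tris(benzyloxy)-5-[chloro(2-ethoxyethoxy)methyl]benzene (racemic α-chloro ether) | CCOCCOC(Cl)c1cc(OCc9ccccc9)c(OCc9ccccc9)c(OCc9ccccc9)c1 | intermediate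

12 | 4,6-bis(benzyloxy)-2-[Ar(2-ethoxyethoxy)methoxy]-3-T-benzaldehyde (both epimers at the acetal carbon) | O=Cc1c(OCc9ccccc9)cc(OCc9ccccc9)c([C@H]3c4c(OCc9ccccc9)cc(OCc9ccccc9)cc4O[C@H](c4cc(OCc9ccccc9)c(OCc9ccccc9)c(OCc9ccccc9)c4)[C@@H]3OCc9ccccc9)c1OC(OCCOCC)c1cc(OCc9ccccc9)c(OCc9ccccc9)c(OCc9ccccc9)c1 | intermediate

13 | 1,5-bis(benzyloxy)-2-ethynyl-3-[Ar(2-ethoxyethoxy)methoxy]-4-T-benzene (both acetal epimers) | C#Cc1c(OCc9ccccc9)cc(OCc9ccccc9)c([C@H]3c4c(OCc9ccccc9)cc(OCc9ccccc9)cc4O[C@H](c4cc(OCc9ccccc9)c(OCc9ccccc9)c(OCc9ccccc9)c4)[C@@H]3OCc9ccccc9)c1OC(OCCOCC)c1cc(OCc9ccccc9)c(OCc9ccccc9)c(OCc9ccccc9)c1 | intermediate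

14 | 3,4,5-tris(benzyloxy)benzoic acid | OC(=O)c1cc(OCc9ccccc9)c(OCc9ccccc9)c(OCc9ccccc9)c1 | starting material

15 | (Z)-2-{2,4-bis(benzyloxy)-6-[Ar(2-ethoxyethoxy)methoxy]-5-T-phenyl}ethenyl 3,4,5-tris(benzyloxy)benzoate (both acetal epimers) | O=C(O/C=C\c2c(OCc9ccccc9)cc(OCc9ccccc9)c([C@H]3c4c(OCc9ccccc9)cc(OCc9ccccc9)cc4O[C@H](c4cc(OCc9ccccc9)c(OCc9ccccc9)c(OCc9ccccc9)c4)[C@@H]3OCc9ccccc9)c2OC(OCCOCC)c1cc(OCc9ccccc9)c(OCc9ccccc9)c(OCc9ccccc9)c1)c1cc(OCc9ccccc9)c(OCc9ccccc9)c(OCc9ccccc9)c1 | intermediate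

16 | E aryl oxocarbenium triflate from 15 (ArCH=O+ on the ring A oxygen, Z-enol gallate intact) | O=C(O/C=C\c2c(OCc9ccccc9)cc(OCc9ccccc9)c([C@H]3c4c(OCc9ccccc9)cc(OCc9ccccc9)cc4O[C@H](c4cc(OCc9ccccc9)c(OCc9ccccc9)c(OCc9ccccc9)c4)[C@@H]3OCc9ccccc9)c2/[O+]=C/c1cc(OCc9ccccc9)c(OCc9ccccc9)c(OCc9ccccc9)c1)c1cc(OCc9ccccc9)c(OCc9ccccc9)c(OCc9ccccc9)c1.[O-]S(=O)(=O)C(F)(F)F | intermediate

17 | 2-Ar-1,3-dioxolan-2-ylium triflate cis-fused across O3 and C4 of the closed ring C (2R,3S; C4–O cis to C3–O; 5,7-bis(benzyloxy), 8-T, 2-Ar) | C5(=[O+][C@@H]6c2c(OCc9ccccc9)cc(OCc9ccccc9)c([C@H]3c4c(OCc9ccccc9)cc(OCc9ccccc9)cc4O[C@H](c4cc(OCc9ccccc9)c(OCc9ccccc9)c(OCc9ccccc9)c4)[C@@H]3OCc9ccccc9)c2O[C@H](c1cc(OCc9ccccc9)c(OCc9ccccc9)c(OCc9ccccc9)c1)[C@@H]6O5)c1cc(OCc9ccccc9)c(OCc9ccccc9)c(OCc9ccccc9)c1.[O-]S(=O)(=O)C(F)(F)F | intermediate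

18 | (2R,3R,4S)-5,7-bis(benzyloxy)-4-(2-ethoxyethoxy)-8-T-2-Ar-chroman-3-yl 3,4,5-tris(benzyloxy)benzoate (2,3-cis-3,4-trans) | O=C(O[C@@H]1[C@@H](OCCOCC)c2c(OCc9ccccc9)cc(OCc9ccccc9)c([C@H]3c4c(OCc9ccccc9)cc(OCc9ccccc9)cc4O[C@H](c4cc(OCc9ccccc9)c(OCc9ccccc9)c(OCc9ccccc9)c4)[C@@H]3OCc9ccccc9)c2O[C@@H]1c1cc(OCc9ccccc9)c(OCc9ccccc9)c(OCc9ccccc9)c1)c1cc(OCc9ccccc9)c(OCc9ccccc9)c(OCc9ccccc9)c1 | intermediate

19 | nonadeca-O-benzyl trimer: 18 in which the 4-(2-ethoxyethoxy) group is replaced, on the same face (4β, 3,4-trans), by C8 of 2 (bottom 3-OH free) | O=C(O[C@@H]1[C@@H](c2c(OCc9ccccc9)cc(OCc9ccccc9)c3c2O[C@H](c2cc(OCc9ccccc9)c(OCc9ccccc9)c(OCc9ccccc9)c2)[C@H](O)C3)c2c(OCc9ccccc9)cc(OCc9ccccc9)c([C@H]3c4c(OCc9ccccc9)cc(OCc9ccccc9)cc4O[C@H](c4cc(OCc9ccccc9)c(OCc9ccccc9)c(OCc9ccccc9)c4)[C@@H]3OCc9ccccc9)c2O[C@@H]1c1cc(OCc9ccccc9)c(OCc9ccccc9)c(OCc9ccccc9)c1)c1cc(OCc9ccccc9)c(OCc9ccccc9)c(OCc9ccccc9)c1 | intermediate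

20 | (−)-epigallocatechin-(4β→8)-(−)-epigallocatechin 3-O-gallate-(4β→8)-(−)-epigallocatechin | O=C(O[C@@H]1[C@@H](c2c(O)cc(O)c3c2O[C@H](c2cc(O)c(O)c(O)c2)[C@H](O)C3)c2c(O)cc(O)c([C@H]3c4c(O)cc(O)cc4O[C@H](c4cc(O)c(O)c(O)c4)[C@@H]3O)c2O[C@@H]1c1cc(O)c(O)c(O)c1)c1cc(O)c(O)c(O)c1 | target

Total steps: 12. Longest linear sequence: 11 steps (steps 1, 2, 3, 4, 5, 7, 8, 9, 10, 11, 12; step 6 is the side branch to the acetal reagent).

Steps most likely to fail

Step 10. Three processes threaten it: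
- Ionisation may take place on the aryl oxygen of the acetal, so that the ring A phenol leaves and C–C bond formation becomes intermolecular and stereochemically loose.
- The top unit may give only weak facial discrimination, so that ring C also forms with the mirror-image triad.
- Protonation of the enol ester may be followed by closure to a benzofuran.

The fallback uses known chemistry only, sets out from 5 and 2 and comes back at 18. TMSOTf-catalysed Friedel–Crafts coupling of 5 with an excess of 2 should give the top–middle dimer with a free 3-OH on the lower unit, 5,7,3′,4′,5′-penta-O-benzyl-8-T-epigallocatechin F1. DDQ with 2-ethoxyethanol should oxidise its only CH2-type benzylic position, C4 of the lower unit (the upper C4–H is a shielded methine), to the 4β-(2-ethoxyethoxy) dimer alcohol F2. Steglich esterification of F2 with 14 (DCC, DMAP, CH2Cl2) gives 18. In this variant ring C of the middle unit comes intact from natural epigallocatechin and only C4 is newly set.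

Step 9. The carboxylic acid may cleave or exchange the acid-labile acetal at 60 °C, the metal-activated alkyne may be attacked by the neighbouring acetal oxygen, or regio- and Z-selectivity may erode. The fallback sets out from 13 and comes back at 15. Rhodium-catalysed trans-hydroboration with pinacolborane ([RhCl(1,5-cyclooctadiene)]2, P(i-Pr)3, Et3N, cyclohexane, rt) should give the (Z)-alkenyl pinacolboronate F3. Oxidative coupling of F3 with the triethylammonium salt of 14 mediated by Cu(OAc)2 under air at rt (Chan–Lam-type enol ester formation, which keeps the alkene geometry) gives 15 without any free acid at elevated temperature.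

Step 4. Alkylation may occur at the carbon para to the hydroxyl (between the two benzyloxy groups), the product phenol may be alkylated a second time, or the electrophile may condense with itself. The fallback sets out from 5 and comes back at 8, so that step 5 is also bypassed. 2,4,6-Trihydroxybenzaldehyde is benzylated twice (BnBr, 2 equiv, K2CO3, DMF; the hydrogen-bonded hydroxyl stays free) to 4,6-bis(benzyloxy)-2-hydroxybenzaldehyde F4. F4 is then used as the nucleophile with 5 and TMSOTf. Its formyl group already occupies one carbon beside the hydroxyl and tames the ring against a second alkylation. O-alkylation followed by Lewis-acid-promoted O-to-C shift to the neighbouring carbon (the behaviour known from aryl C-glycosylation of such hydroxy carbonyl arenes) should give 8 directly.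

Further compounds

F1 | step 10 | 5,7,3′,4′,5′-penta-O-benzyl-8-T-(−)-epigallocatechin (top–middle dimer, lower 3-OH free) | O[C@@H]1Cc2c(OCc9ccccc9)cc(OCc9ccccc9)c([C@H]3c4c(OCc9ccccc9)cc(OCc9ccccc9)cc4O[C@H](c4cc(OCc9ccccc9)c(OCc9ccccc9)c(OCc9ccccc9)c4)[C@@H]3OCc9ccccc9)c2O[C@@H]1c1cc(OCc9ccccc9)c(OCc9ccccc9)c(OCc9ccccc9)c1

F2 | step 10 | (2R,3R,4S)-5,7-bis(benzyloxy)-4-(2-ethoxyethoxy)-8-T-2-Ar-chroman-3-ol (2,3-cis-3,4-trans) | O[C@@H]1[C@@H](OCCOCC)c2c(OCc9ccccc9)cc(OCc9ccccc9)c([C@H]3c4c(OCc9ccccc9)cc(OCc9ccccc9)cc4O[C@H](c4cc(OCc9ccccc9)c(OCc9ccccc9)c(OCc9ccccc9)c4)[C@@H]3OCc9ccccc9)c2O[C@@H]1c1cc(OCc9ccccc9)c(OCc9ccccc9)c(OCc9ccccc9)c1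

F3 | step 9 | 2-[(Z)-2-{2,4-bis(benzyloxy)-6-[Ar(2-ethoxyethoxy)methoxy]-5-T-phenyl}ethenyl]-4,4,5,5-tetramethyl-1,3,2-dioxaborolane | CC1(C)OB(OC1(C)C)/C=C\c2c(OCc9ccccc9)cc(OCc9ccccc9)c([C@H]3c4c(OCc9ccccc9)cc(OCc9ccccc9)cc4O[C@H](c4cc(OCc9ccccc9)c(OCc9ccccc9)c(OCc9ccccc9)c4)[C@@H]3OCc9ccccc9)c2OC(OCCOCC)c1cc(OCc9ccccc9)c(OCc9ccccc9)c(OCc9ccccc9)c1

F4 | step 4 | 4,6-bis(benzyloxy)-2-hydroxybenzaldehyde | O=Cc1c(O)cc(OCc9ccccc9)cc1OCc9ccccc9
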